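**Retrosynthetic overview**
1. Target ⇒ 7-O-prenylation (prenyl bromide) of (2R,3R)-3'-O-methyltaxifolin.
2. Ring C of that flavanonol ⇒ α-ketol ring expansion of a (2R,3R)-2-aryl-3-hydroxy-2,3-dihydrobenzofuran-3-carbaldehyde: the ring bond C2–C3 shifts to the formyl carbon, C2 keeps its configuration and C3 is created in the shift.
3. That aldehyde ⇒ its methyl ester ⇒ asymmetric interrupted Feist–Benary annulation of phloroglucinol (ring A) with a β-chloro-α-keto ester carrying ring B (C–C bond first, then O–C bond).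
4. Keto ester ⇒ Darzens condensation of O-pivaloylvanillin with methyl dichloroacetate; vanillin ⇒ guaiacol + glyoxylic acid; guaiacol ⇒ catechol; phloroglucinol ⇒ resorcinol (C–H borylation/oxidation).
5. Ring order: rings A and B come from benzenediols; the five-membered O-heterocycle is closed first and then enlarged to the six-membered ring C.

Assumption: the quinidine-derived squaramide of step 6 is taken to give the 3R series drawn; if it gives the mirror image, its quinine-derived pseudo-enantiomer is used.

**Step 1**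
Reactants: 1 catechol (benzene-1,2-diol)
Product: 2 guaiacol (2-methoxyphenol)
Conditions: MeI (1.0 equiv), K2CO3 (1.0 equiv), acetone, reflux
Reagents that add atoms: iodomethane, CI
Why: Williamson ether synthesis on a symmetric diol, where one equivalent of MeI and base gives mainly the monoether (veratrole and catechol are removed by extraction and distillation); no stereocentre.

**Step 2**
Reactants: 2 guaiacol; 3 glyoxylic acid
Product: 5 vanillin (4-hydroxy-3-methoxybenzaldehyde), via mandelic acid adduct 4 (not isolated)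
Conditions: OHCCO2H (aq.), NaOH, H2O, 25 °C; then CuSO4 (cat.), air (O2), NaOH, 95 °C; H2SO4
Reagents that add atoms: none
Why: para-selective electrophilic aromatic hydroxyalkylation of the phenoxide by glyoxylate, then copper-catalysed oxidative decarboxylation of the mandelic acid (the industrial guaiacol-to-vanillin sequence); no stereocentre survives.

**Step 3**
Reactants: 5 vanillin
Product: 6 4-formyl-2-methoxyphenyl pivalate
Conditions: PivCl, Et3N, DMAP (cat.), CH2Cl2, 0 → 25 °C
Reagents that add atoms: pivaloyl chloride, CC(C)(C)C(Cl)=O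
Why: O-acylation; the pivalate prevents quinone-methide formation from the later benzylic chloride, survives LiN(SiMe3)2 and NaHCO3, and is removed without an extra step by iBu2AlH in step 7.

**Step 4**
Reactants: 6 4-formyl-2-methoxyphenyl pivalate; 7 methyl dichloroacetate
Product: 9 methyl 3-chloro-3-[3-methoxy-4-(pivaloyloxy)phenyl]-2-oxopropanoate (racemic), via chloroglycidate 8 (not isolated)
Conditions: 7, LiN(SiMe3)2, THF, −78 °C; then 6, −78 → 25 °C; MgBr2·OEt2 (10 mol %), 25 °C
Reagents that add atoms: none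
Why: Darzens condensation gives the 2-chloroglycidate, which isomerises by 1,2-chloride shift to the β-chloro-α-keto ester (known for anisaldehyde); the C–Cl centre is racemic and epimerises through the enol, which step 6 exploits.

**Step 5**
Reactants: 10 resorcinol (benzene-1,3-diol)
Product: 13 phloroglucinol (benzene-1,3,5-triol), via bis-silyl ether 11 (not isolated), via arylboronate 12 (not isolated)
Conditions: (Me3Si)2NH, 100 °C; then [Ir(OMe)(cod)]2 (1.5 mol %), dtbpy (3 mol %), B2pin2 (1.0 equiv), hexane, 80 °C; then H2O2, NaOH, THF/H2O, 0 °C; HCl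
Reagents that add atoms: hydrogen peroxide, OO
Why: iridium-catalysed C–H borylation is sterically directed to C5, the only position not ortho to a silyloxy group, and oxidation of the C–B bond with desilylation gives the triol (one-pot borylation/oxidation); no stereocentre.

**Step 6**
Reactants: 13 phloroglucinol (1.5 equiv); 9 methyl 3-chloro-3-[3-methoxy-4-(pivaloyloxy)phenyl]-2-oxopropanoate
Product: 15 methyl (2R,3R)-3,4,6-trihydroxy-2-[3-methoxy-4-(pivaloyloxy)phenyl]-2,3-dihydro-1-benzofuran-3-carboxylate (aryl cis to 3-OH), via chlorohydrin 14 (not isolated)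
Conditions: quinidine-derived 3,5-bis(trifluoromethyl)phenyl squaramide (10 mol %), NaHCO3 (1.5 equiv), 2-MeTHF, −30 → 20 °C
Reagents that add atoms: none
Why: cinchona-catalysed interrupted Feist–Benary annulation, in which a ring carbon of phloroglucinol adds to the squaramide-bound keto carbonyl anti to the C–Cl bond of the rapidly epimerising 9 (Felkin–Anh, dynamic kinetic resolution) and sets C3, and the neighbouring phenol then displaces chloride by 5-exo-tet SN2 with inversion and sets C2 with the aryl group cis to the 3-OH.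

**Step 7**
Reactants: 15 methyl (2R,3R)-3,4,6-trihydroxy-2-[3-methoxy-4-(pivaloyloxy)phenyl]-2,3-dihydro-1-benzofuran-3-carboxylate
Product: 16 (2R,3R)-3,4,6-trihydroxy-2-(4-hydroxy-3-methoxyphenyl)-2,3-dihydro-1-benzofuran-3-carbaldehyde
Conditions: iBu2AlH (7 equiv), CH2Cl2/THF, −78 → −50 °C; aq. potassium sodium tartrate (KNaC4H4O6)
Reagents that add atoms: none
Why: partial ester reduction stops at the chelated aluminium hemiacetal of the α-aluminoxy ester and gives the aldehyde on work-up, the aryl pivalate is cleaved reductively in the same pot, and neither stereocentre is touched.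

**Step 8**
Reactants: 16 (2R,3R)-3,4,6-trihydroxy-2-(4-hydroxy-3-methoxyphenyl)-2,3-dihydro-1-benzofuran-3-carbaldehyde
Product: 17 (2R,3R)-3,5,7-trihydroxy-2-(4-hydroxy-3-methoxyphenyl)-2,3-dihydro-4H-chromen-4-one (3'-O-methyltaxifolin)
Conditions: DBU (0.3 equiv), MeOH, 0 → 25 °C, argon; AcOH quench
Reagents that add atoms: none
Why: Proposed new method: base-triggered α-ketol (acyloin) ring expansion of a 3-hydroxy-2,3-dihydrobenzofuran-3-carbaldehyde to a 3-hydroxychroman-4-one, in which the peri phenoxide acts as internal base for the tertiary 3-OH and the resulting alkoxide pushes the ring bond C2–C3 onto the formyl carbon (1,2-shift with retention at C2, so 2R is carried over), the ring-A carbon cannot compete because the ring fusion forbids the bisected phenonium geometry, the transoid rotamer (formyl oxygen anti to the anionic C3–O and lying over the ring face that carries only H at C2) exposes the formyl face that becomes 3R and hence the trans product, and the change from an aldehyde to a hydrogen-bonded aryl ketone drives the step; the closest known reaction type is the α-ketol rearrangement of tertiary α-hydroxy aldehydes and ketones (for example the D-homoannulation of 17-hydroxy-20-keto steroids, transoid under base and cisoid under Lewis acids), which has not been shown on this ring system.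

**Step 9**
Reactants: 17 (2R,3R)-3'-O-methyltaxifolin; 18 prenyl bromide (1-bromo-3-methylbut-2-ene, 1.05 equiv)
Product: 19 (2R,3R)-3,5-dihydroxy-2-(4-hydroxy-3-methoxyphenyl)-7-[(3-methylbut-2-en-1-yl)oxy]-2,3-dihydro-4H-chromen-4-one (target)
Conditions: K2CO3 (1.05 equiv), acetone, 0 → 25 °C, argon
Reagents that add atoms: none
Why: Williamson O-alkylation at the most acidic phenol, since 7-OH (para to the carbonyl) is ionised selectively by one equivalent of carbonate while 5-OH is hydrogen-bonded to C4=O and 4'-OH and 3-OH are less acidic; the brief mild base leaves C2 and C3 unchanged.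

**Compound list**
1 | catechol | Oc1ccccc1O | starting material
2 | guaiacol | COc1ccccc1O | intermediate
3 | glyoxylic acid | O=CC(=O)O | starting material
4 | 4-hydroxy-3-methoxymandelic acid (racemic, not isolated) | COc1cc(C(O)C(=O)O)ccc1O | intermediate
5 | vanillin | COc1cc(C=O)ccc1O | intermediate
6 | 4-formyl-2-methoxyphenyl pivalate | COc1cc(C=O)ccc1OC(=O)C(C)(C)C | intermediate
7 | methyl dichloroacetate | COC(=O)C(Cl)Cl | starting material
8 | methyl 2-chloro-3-[3-methoxy-4-(pivaloyloxy)phenyl]oxirane-2-carboxylate (racemic, not isolated) | COC(=O)C1(Cl)OC1c1ccc(OC(=O)C(C)(C)C)c(OC)c1 | intermediate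
9 | methyl 3-chloro-3-[3-methoxy-4-(pivaloyloxy)phenyl]-2-oxopropanoate (racemic) | COC(=O)C(=O)C(Cl)c1ccc(OC(=O)C(C)(C)C)c(OC)c1 | intermediate
10 | resorcinol | Oc1cccc(O)c1 | starting material
11 | 1,3-bis(trimethylsilyloxy)benzene (not isolated) | C[Si](C)(C)Oc1cccc(O[Si](C)(C)C)c1 | intermediate
12 | 2-[3,5-bis(trimethylsilyloxy)phenyl]-4,4,5,5-tetramethyl-1,3,2-dioxaborolane (not isolated) | C[Si](C)(C)Oc1cc(O[Si](C)(C)C)cc(c1)B1OC(C)(C)C(C)(C)O1 | intermediate
13 | phloroglucinol | Oc1cc(O)cc(O)c1 | intermediate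
14 | methyl (2S,3S)-3-chloro-2-hydroxy-3-[3-methoxy-4-(pivaloyloxy)phenyl]-2-(2,4,6-trihydroxyphenyl)propanoate (not isolated) | COC(=O)[C@@](O)(c1c(O)cc(O)cc1O)[C@@H](Cl)c1ccc(OC(=O)C(C)(C)C)c(OC)c1 | intermediate
15 | methyl (2R,3R)-3,4,6-trihydroxy-2-[3-methoxy-4-(pivaloyloxy)phenyl]-2,3-dihydro-1-benzofuran-3-carboxylate | COc1cc([C@H]2Oc3cc(O)cc(O)c3[C@]2(O)C(=O)OC)ccc1OC(=O)C(C)(C)C | intermediate
16 | (2R,3R)-3,4,6-trihydroxy-2-(4-hydroxy-3-methoxyphenyl)-2,3-dihydro-1-benzofuran-3-carbaldehyde | COc1cc([C@H]2Oc3cc(O)cc(O)c3[C@]2(O)C=O)ccc1O | intermediate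
17 | (2R,3R)-3,5,7-trihydroxy-2-(4-hydroxy-3-methoxyphenyl)-2,3-dihydro-4H-chromen-4-one | COc1cc([C@H]2Oc3cc(O)cc(O)c3C(=O)[C@@H]2O)ccc1O | intermediate
18 | prenyl bromide | CC(C)=CCBr | starting material
19 | (2R,3R)-3,5-dihydroxy-2-(4-hydroxy-3-methoxyphenyl)-7-[(3-methylbut-2-en-1-yl)oxy]-2,3-dihydro-4H-chromen-4-one | COc1cc([C@H]2Oc3cc(OCC=C(C)C)cc(O)c3C(=O)[C@@H]2O)ccc1O | target

**Step count**
Total: 9 steps. Longest linear sequence: 8 steps (1, 2, 3, 4, 6, 7, 8, 9 from catechol); step 5 is the side branch.

**Three steps most likely to fail, with fallbacks**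

Step 6, the asymmetric annulation. This substrate pair is untested: the ee or the cis/trans ratio at C2 may be low, and C-benzylation of phloroglucinol at the C–Cl carbon may compete. The fallback replaces catalyst control by a covalent auxiliary; it sets out from 6 (with 13) and comes back at 16. (−)-8-Phenylmenthol is acylated with Cl2CHCOCl to (1R,2S,5R)-5-methyl-2-(2-phenylpropan-2-yl)cyclohexyl dichloroacetate F1. Darzens condensation of F1 with 6 under the conditions of step 4 gives the auxiliary keto ester (1R,2S,5R)-5-methyl-2-(2-phenylpropan-2-yl)cyclohexyl 3-chloro-3-[3-methoxy-4-(pivaloyloxy)phenyl]-2-oxopropanoate F2. Annulation of F2 with 13 under achiral conditions (MgBr2·OEt2, Et3N, CH2Cl2, −40 °C) relies on the cumyl group shielding one face of the chelated keto ester (auxiliary-controlled addition to α-keto esters; the antipodal auxiliary is taken if the shielded face is the wrong one). It gives the auxiliary ester (1R,2S,5R)-5-methyl-2-(2-phenylpropan-2-yl)cyclohexyl (2R,3R)-3,4,6-trihydroxy-2-[3-methoxy-4-(pivaloyloxy)phenyl]-2,3-dihydro-1-benzofuran-3-carboxylate F3. iBu2AlH as in step 7 then cleaves auxiliary and pivalate and gives 16.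

Step 8, the proposed ring expansion. It may take the cisoid course and give the 2,3-cis isomer, 16 may dehydrate to the aromatic 2-arylbenzofuran-3-carbaldehyde, or base may open the ring of 17. The fallback uses only known reactions and builds ring C directly; it sets out from 9 (with 13) and comes back at 17.
- Dynamic kinetic asymmetric transfer hydrogenation of 9 (RuCl[(S,S)-TsDPEN](p-cymene) or its enantiomer, whichever gives the 2S alcohol; HCO2H/Et3N) gives methyl (2S,3R)-3-chloro-2-hydroxy-3-[3-methoxy-4-(pivaloyloxy)phenyl]propanoate F4.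
- K2CO3 in acetone closes it to the trans-glycidate methyl (2R,3S)-3-[3-methoxy-4-(pivaloyloxy)phenyl]oxirane-2-carboxylate F5.
- Phloroglucinol 13 (K2CO3, DMF) opens the epoxide at the benzylic carbon with inversion to methyl (2R,3R)-3-(3,5-dihydroxyphenoxy)-2-hydroxy-3-[3-methoxy-4-(pivaloyloxy)phenyl]propanoate F6.
- LiOH cleaves both esters to (2R,3R)-3-(3,5-dihydroxyphenoxy)-2-hydroxy-3-(4-hydroxy-3-methoxyphenyl)propanoic acid F7.
- Intramolecular Friedel–Crafts acylation ((CF3CO)2O, then BF3·OEt2, 0 °C; aqueous NaHCO3 work-up) closes ring C and gives 17.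

Step 9, the final prenylation. Four hydroxyl groups compete, C-alkylation at C6/C8 is possible, and the flavanonol is base-sensitive. The fallback sets out from 17 and ends at 19: Mitsunobu etherification with 3-methylbut-2-en-1-ol (PPh3, DIAD, THF, 0 °C), which activates the alcohol under nearly neutral conditions and couples only the most acidic phenol (7-OH). It makes no new compound.

**Further compounds**
F1 | step 6 | (1R,2S,5R)-5-methyl-2-(2-phenylpropan-2-yl)cyclohexyl dichloroacetate | ClC(Cl)C(=O)O[C@@H]1C[C@H](C)CC[C@H]1C(C)(C)c1ccccc1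
F2 | step 6 | (1R,2S,5R)-5-methyl-2-(2-phenylpropan-2-yl)cyclohexyl 3-chloro-3-[3-methoxy-4-(pivaloyloxy)phenyl]-2-oxopropanoate | COc1cc(C(Cl)C(=O)C(=O)O[C@@H]2C[C@H](C)CC[C@H]2C(C)(C)c2ccccc2)ccc1OC(=O)C(C)(C)C
F3 | step 6 | (1R,2S,5R)-5-methyl-2-(2-phenylpropan-2-yl)cyclohexyl (2R,3R)-3,4,6-trihydroxy-2-[3-methoxy-4-(pivaloyloxy)phenyl]-2,3-dihydro-1-benzofuran-3-carboxylate | COc1cc([C@H]2Oc3cc(O)cc(O)c3[C@]2(O)C(=O)O[C@@H]2C[C@H](C)CC[C@H]2C(C)(C)c2ccccc2)ccc1OC(=O)C(C)(C)C
F4 | step 8 | methyl (2S,3R)-3-chloro-2-hydroxy-3-[3-methoxy-4-(pivaloyloxy)phenyl]propanoate | COC(=O)[C@H](O)[C@H](Cl)c1ccc(OC(=O)C(C)(C)C)c(OC)c1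
F5 | step 8 | methyl (2R,3S)-3-[3-methoxy-4-(pivaloyloxy)phenyl]oxirane-2-carboxylate | COC(=O)[C@@H]1O[C@H]1c1ccc(OC(=O)C(C)(C)C)c(OC)c1
F6 | step 8 | methyl (2R,3R)-3-(3,5-dihydroxyphenoxy)-2-hydroxy-3-[3-methoxy-4-(pivaloyloxy)phenyl]propanoate | COC(=O)[C@H](O)[C@H](Oc1cc(O)cc(O)c1)c1ccc(OC(=O)C(C)(C)C)c(OC)c1
F7 | step 8 | (2R,3R)-3-(3,5-dihydroxyphenoxy)-2-hydroxy-3-(4-hydroxy-3-methoxyphenyl)propanoic acid | OC(=O)[C@H](O)[C@H](Oc1cc(O)cc(O)c1)c1ccc(O)c(OC)c1
F0 | step 9 | none | none
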